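**Retrosynthetic overview**
- The aryl C(=O)–CH2 bond of the β-diketone is cut first. It is made by directed formyl C–H activation of a salicylaldehyde-type chromene and insertion of a benzoylcarbene equivalent (a β-keto sulfoxonium ylide), not by Claisen or Baker–Venkataraman chemistry.
- The ylide comes from trimethylsulfoxonium iodide and benzoyl chloride.
- The chromene aldehyde comes from 2,4-dihydroxy-6-methoxybenzaldehyde and prenal by formal [3+3] annulation (C-alkylation, ortho-quinone methide, oxa-6π).
- Ring order: both benzene rings are bought; the pyran ring is the only ring formed (step 1). No protecting groups are used.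

Assumption: the target has no stereocentre (it is achiral, drawn as the diketo tautomer of a chelated enol), so no stereocontrol is needed; the aldehyde starting material of step 1 is taken as a catalogue compound.

**Step 1**
Reactants: 1 2,4-dihydroxy-6-methoxybenzaldehyde; 2 3-methylbut-2-enal (prenal)
Product: 5 5-hydroxy-7-methoxy-2,2-dimethyl-2H-chromene-6-carbaldehyde, via benzylic carbinol adduct 3 (not isolated), via ortho-quinone methide 4 (not isolated)
Conditions: 2 (2 equiv), pyridine, 120 °C, sealed tube, 16 h
Reagents that add atoms: none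
Why: Base-mediated aldol-type C-alkylation, dehydration to the ortho-quinone methide and oxa-6π electrocyclisation (formal [3+3] chromenylation); the CHO···HO-2 chelate leaves only the 4-OH free and fixes C3=C4 double-bond character, so the pyran closes on C3/O4 and gives the 5-OH/6-CHO/7-OMe pattern, with no stereocentre formed.

**Step 2**
Reactants: 6 trimethylsulfoxonium iodide; 7 benzoyl chloride
Product: 10 2-[dimethyl(oxo)-λ6-sulfanylidene]-1-phenylethan-1-one, via dimethylsulfoxonium methylide 8 (not isolated), via dimethyl(phenacyl)sulfoxonium chloride 9 (not isolated)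
Conditions: 6 (3 equiv), KOtBu (3 equiv), THF, reflux, 2 h; then 7 (1 equiv), 0 °C to rt
Reagents that add atoms: none
Why: Corey–Chaykovsky ylide generation followed by C-acylation of the methylide; a second equivalent of methylide deprotonates the acylsulfoxonium salt to give the stabilised, bench-stable β-keto sulfoxonium ylide.

**Step 3**
Reactants: 5 5-hydroxy-7-methoxy-2,2-dimethyl-2H-chromene-6-carbaldehyde; 10 2-[dimethyl(oxo)-λ6-sulfanylidene]-1-phenylethan-1-one
Product: 11 1-(5-hydroxy-7-methoxy-2,2-dimethyl-2H-chromen-6-yl)-3-phenylpropane-1,3-dione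
Conditions: 10 (1.3 equiv), [Cp*RhCl2]2 (2.5 mol%), AgSbF6 (10 mol%), NaOAc (50 mol%), DCE, 50 °C, N2; neutral work-up
Reagents that add atoms: none
Why: Proposed new method: phenoxide-directed Cp*Rh(III) activation of the formyl C–H gives a catalyst-bound five-membered acyl-rhodium chelate, which takes up the ylide as a rhodium carbene (loss of DMSO), undergoes migratory insertion and is protonated by AcOH to release the 1,3-diketone; the closest known reaction type is the Rh(III)-catalysed aldehyde C–H activation/annulation of salicylaldehydes with sulfoxonium ylides or diazo ketones to flavones, where this o-hydroxyaryl 1,3-diketone is the intermediate before acid-promoted cyclodehydration, and here acetate buffering, no Brønsted acid additive and 50 °C are chosen to stop at the diketone; no stereocentre is formed.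

**Compound list**
1 | 2,4-dihydroxy-6-methoxybenzaldehyde | O=Cc1c(O)cc(O)cc1OC | starting material
2 | 3-methylbut-2-enal (prenal) | CC(C)=CC=O | starting material
3 | 2,4-dihydroxy-3-(1-hydroxy-3-methylbut-2-en-1-yl)-6-methoxybenzaldehyde (racemic carbinol adduct) | COc1cc(O)c(C(O)C=C(C)C)c(O)c1C=O | intermediate
4 | 2-hydroxy-6-methoxy-3-(3-methylbut-2-en-1-ylidene)-4-oxocyclohexa-1,5-diene-1-carbaldehyde (ortho-quinone methide) | COC1=CC(=O)C(=CC=C(C)C)C(O)=C1C=O | intermediate
5 | 5-hydroxy-7-methoxy-2,2-dimethyl-2H-chromene-6-carbaldehyde | COc1cc2c(c(O)c1C=O)C=CC(C)(C)O2 | intermediate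
6 | trimethylsulfoxonium iodide | C[S+](C)(C)=O.[I-] | starting material
7 | benzoyl chloride | O=C(Cl)c1ccccc1 | starting material
8 | dimethylsulfoxonium methylide | [CH2-][S+](C)(C)=O | intermediate
9 | dimethyl(phenacyl)sulfoxonium chloride | C[S+](C)(=O)CC(=O)c1ccccc1.[Cl-] | intermediate
10 | 2-[dimethyl(oxo)-λ6-sulfanylidene]-1-phenylethan-1-one | CS(C)(=O)=CC(=O)c1ccccc1 | intermediate
11 | 1-(5-hydroxy-7-methoxy-2,2-dimethyl-2H-chromen-6-yl)-3-phenylpropane-1,3-dione (achiral) | COc1cc2c(c(O)c1C(=O)CC(=O)c1ccccc1)C=CC(C)(C)O2 | target

**Totals**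
Total step count: 3 (two in the main line, one for the ylide). Longest linear sequence: 2 steps (1 → 5 → 11).

**Steps most likely to fail, with fallbacks**

Most at risk is step 3, the key C–H acylmethylation. The formyl group of 5 is electron-rich and flanked by OH and OMe, so C–H activation may be slow. The vinylic C4–H peri to the 5-OH is a possible competing site. The product can also cyclodehydrate to the pyranoflavone if the medium turns acidic or hot. The fallback sets out from 5 and comes back to the route at 11. Compound 5 is protected (NaH, MOMCl, DMF, 0 °C) as 7-methoxy-5-(methoxymethoxy)-2,2-dimethyl-2H-chromene-6-carbaldehyde F1. The lithium enolate of acetophenone (LDA, THF, −78 °C) adds to it in an aldol reaction to give racemic 3-hydroxy-3-[7-methoxy-5-(methoxymethoxy)-2,2-dimethyl-2H-chromen-6-yl]-1-phenylpropan-1-one F2. Dess–Martin oxidation (NaHCO3, CH2Cl2, rt) then gives 1-[7-methoxy-5-(methoxymethoxy)-2,2-dimethyl-2H-chromen-6-yl]-3-phenylpropane-1,3-dione F3. Brief 2 M HCl in MeOH–THF at rt removes the carbonyl-flanked MOM group, which should cleave faster than the diketone cyclodehydrates, and gives 11.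

Second is step 1. The pyran could close in part on C5 instead of C3, giving the 7-hydroxy-5-methoxy isomer (told apart by the NOE from OMe to H-8 versus H-4). The ortho-quinone methide can also oligomerise in hot pyridine. The fallback sets out from 1 and comes back at 5. The unchelated 4-OH is alkylated selectively with 3-chloro-3-methylbut-1-yne (K2CO3, KI, CuI cat., acetone, reflux) to give 2-hydroxy-6-methoxy-4-[(2-methylbut-3-yn-2-yl)oxy]benzaldehyde F4. Heating F4 (N,N-diethylaniline, 180 °C) triggers the aryl propargyl ether Claisen rearrangement, 1,5-H shift and oxa-6π closure. This cascade is steered to C3 by the same chelate-fixed C3=C4 bond and delivers 5.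

Third is step 2, where double acylation of the methylide or hydrolysis of 7 can lower the yield of 10. The fallback sets out from 7 and comes back at 11. Compound 7 is treated with trimethylsilyldiazomethane (2 equiv, MeCN–THF, 0 °C) to give 2-diazo-1-phenylethan-1-one F5. F5 replaces 10 as the carbene source in the Cp*Rh(III) coupling with 5 under the step 3 catalyst system, with nitrogen as the leaving group, and gives 11.

**Further compounds**
F1 | step 3 | 7-methoxy-5-(methoxymethoxy)-2,2-dimethyl-2H-chromene-6-carbaldehyde | COCOc1c(C=O)c(OC)cc2OC(C)(C)C=Cc12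
F2 | step 3 | 3-hydroxy-3-[7-methoxy-5-(methoxymethoxy)-2,2-dimethyl-2H-chromen-6-yl]-1-phenylpropan-1-one (racemic) | COCOc1c(C(O)CC(=O)c3ccccc3)c(OC)cc2OC(C)(C)C=Cc12
F3 | step 3 | 1-[7-methoxy-5-(methoxymethoxy)-2,2-dimethyl-2H-chromen-6-yl]-3-phenylpropane-1,3-dione | COCOc1c(C(=O)CC(=O)c3ccccc3)c(OC)cc2OC(C)(C)C=Cc12
F4 | step 1 | 2-hydroxy-6-methoxy-4-[(2-methylbut-3-yn-2-yl)oxy]benzaldehyde | COc1cc(OC(C)(C)C#C)cc(O)c1C=O
F5 | step 2 | 2-diazo-1-phenylethan-1-one | [N-]=[N+]=CC(=O)c1ccccc1
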